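**Retrosynthetic overview**

1. Target 22 ⇒ alcohol 18 (N-Boc, side-chain O-TBS) + (E)-oct-2-enoic acid 19: Yamaguchi esterification, then one acidic deprotection.
2. 18 ⇒ cycloadduct 16 by a single hydrogenation (C7=C8 saturated, N-Cbz exchanged for N-Boc, O-benzyl removed).
3. 16 ⇒ acyclic triene 15 by an intramolecular Diels–Alder reaction of an N-acyl-1-aminodiene with a cis-olefin. C4a–C8a and C5–C6 form together, so the carbocycle and the piperidine ring close in the same step and C4a, C5 and C8a are set at once.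
4. 15 ⇒ amine 12 + crotonaldehyde 13; 12 ⇒ Z-selective cross-metathesis of allyl carbinol ether 10 with alkene 5.
5. 10 ⇐ N-Boc-D-alaninol 6 (C2 from the chiral pool, C3 by catalyst-controlled allylation); 5 ⇐ (R)-2-propyloxirane 1 (C5′ from the chiral pool).

Assumption: quinoline numbering is used (N1, C2-methyl, C3-ester, C5-side chain, primed side-chain carbons), and the (S)-ligand is taken as the catalyst enantiomer that attacks the Si face of aldehyde 8 in step 3; if the sense is the opposite, the mirror-image ligand is used in the same step.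

**Route**

Step 1
Reactants: 1 (2R)-2-propyloxirane; 2 5-bromopent-1-ene
Product: 4 (4R)-dec-9-en-4-ol, via pent-4-enylmagnesium bromide 3 (not isolated)
Conditions: Mg, THF, 25–40 °C; then CuI (10 mol %), 1, −30 → 0 °C; then H2O
Reagents that add atoms: none
Why: Copper-catalysed Grignard ring-opening of the epoxide (SN2 at the unsubstituted carbon) leaves the epoxide stereocentre untouched, so the (R)-carbinol that becomes C5′ comes directly from the chiral pool.

Step 2
Reactants: 4 (4R)-dec-9-en-4-ol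
Product: 5 tert-butyl{[(4R)-dec-9-en-4-yl]oxy}dimethylsilane
Conditions: TBSCl, imidazole, DMF, rt
Reagents that add atoms: tert-butyldimethylsilyl chloride, CC(C)(C)[Si](C)(C)Cl
Why: Imidazole-promoted silyl ether formation masks the side-chain alcohol until the last step without touching the stereocentre.

Step 3
Reactants: 6 tert-butyl N-[(2R)-1-hydroxypropan-2-yl]carbamate (N-Boc-D-alaninol); 7 allyl acetate (5 equiv)
Product: 9 tert-butyl N-[(2R,3S)-3-hydroxyhex-5-en-2-yl]carbamate, via N-Boc-D-alaninal 8 (not isolated)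
Conditions: [Ir(cod)Cl]2 (2.5 mol %), (S)-SEGPHOS (5 mol %), 4-chloro-3-nitrobenzoic acid (10 mol %), Cs2CO3 (20 mol %), THF, 100 °C, sealed tube
Reagents that add atoms: none
Why: In this Krische iridium-catalysed transfer-hydrogenative carbonyl allylation the alcohol is dehydrogenated to aldehyde 8 only transiently, so C2 does not epimerise, and the chiral allyl-iridium complex delivers allyl to the Si face under catalyst control, setting the 3S carbinol anti to the C2 nitrogen.

Step 4
Reactants: 9 tert-butyl N-[(2R,3S)-3-hydroxyhex-5-en-2-yl]carbamate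
Product: 10 tert-butyl N-[(2R,3S)-3-(benzyloxy)hex-5-en-2-yl]carbamate
Conditions: 2-benzyloxy-1-methylpyridinium triflate (2 equiv), MgO (2 equiv), PhCF3, 85 °C
Reagents that add atoms: 2-(benzyloxy)-1-methylpyridin-1-ium trifluoromethanesulfonate, C[n+]1ccccc1OCc1ccccc1.[O-]S(=O)(=O)C(F)(F)F
Why: Neutral benzyl transfer from the 2-benzyloxypyridinium salt (Dudley benzylation) etherifies the secondary alcohol without strong base, so N-benzylation and oxazolidinone formation from the NH-Boc group do not compete and no stereocentre is touched.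

Step 5
Reactants: 10 tert-butyl N-[(2R,3S)-3-(benzyloxy)hex-5-en-2-yl]carbamate; 5 tert-butyl{[(4R)-dec-9-en-4-yl]oxy}dimethylsilane (3 equiv)
Product: 11 tert-butyl N-[(2R,3S,5Z,11R)-3-(benzyloxy)-11-{[tert-butyl(dimethyl)silyl]oxy}tetradec-5-en-2-yl]carbamate
Conditions: Ru(NO3)(=CH-C6H4-2-OiPr)(C,C-cyclometalated 1-adamantyl-3-(2,6-diisopropylphenyl)imidazolin-2-ylidene) (5 mol %), THF, 35 °C, static vacuum
Reagents that add atoms: none
Why: Z-selective olefin cross-metathesis with the cyclometalated ruthenium nitrate catalyst joins the two terminal alkenes through an all-syn ruthenacyclobutane, giving the cis-olefin whose geometry later fixes C5, with loss of ethene and no change at the stereocentres.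

Step 6
Reactants: 11 tert-butyl N-[(2R,3S,5Z,11R)-3-(benzyloxy)-11-{[tert-butyl(dimethyl)silyl]oxy}tetradec-5-en-2-yl]carbamate
Product: 12 (2R,3S,5Z,11R)-3-(benzyloxy)-11-{[tert-butyl(dimethyl)silyl]oxy}tetradec-5-en-2-amine
Conditions: TMSOTf, 2,6-lutidine, CH2Cl2, 0 °C; then MeOH, rt
Reagents that add atoms: none
Why: Silyl triflate-mediated Boc cleavage (O-silylation, loss of the tert-butyl cation, methanolysis of the silyl carbamate) frees the primary amine under conditions that leave the TBS ether, the benzyl ether and the cis-olefin intact.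

Step 7
Reactants: 12 (2R,3S,5Z,11R)-3-(benzyloxy)-11-{[tert-butyl(dimethyl)silyl]oxy}tetradec-5-en-2-amine; 13 (2E)-but-2-enal
Product: 15 benzyl N-[(1E)-buta-1,3-dien-1-yl]-N-[(2R,3S,5Z,11R)-3-(benzyloxy)-11-{[tert-butyl(dimethyl)silyl]oxy}tetradec-5-en-2-yl]carbamate, via N-crotylidene imine 14 (not isolated)
Conditions: 13, 4 Å MS, Et2O, 0 °C → rt; filter, concentrate; NaN(SiMe3)2, THF, −78 °C; then CbzCl, −78 → 0 °C
Reagents that add atoms: benzyl chloroformate, O=C(Cl)OCc1ccccc1
Why: Imine condensation gives 1-azadiene 14, and N-acylation of its sodium 1-azapentadienyl anion by the chloroformate (dienamide synthesis by deprotonation–acylation of a conjugated imine) gives the (E)-N-acyl-1-amino-1,3-diene without change at any stereocentre.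

Step 8
Reactants: 15 benzyl N-[(1E)-buta-1,3-dien-1-yl]-N-[(2R,3S,5Z,11R)-3-(benzyloxy)-11-{[tert-butyl(dimethyl)silyl]oxy}tetradec-5-en-2-yl]carbamate
Product: 16 benzyl (2R,3S,4aR,5R,8aS)-3-(benzyloxy)-5-[(5R)-5-{[tert-butyl(dimethyl)silyl]oxy}octyl]-2-methyl-3,4,4a,5,6,8a-hexahydroquinoline-1(2H)-carboxylate
Conditions: toluene (0.01 M), N,O-bis(trimethylsilyl)acetamide (0.1 equiv), BHT (cat.), silylated sealed tube, 200–210 °C, 24 h
Reagents that add atoms: none
Why: The intramolecular Diels–Alder reaction of the N-acyl-1-aminodiene with the tethered cis-olefin closes the carbocycle and the piperidine together, where suprafacial addition to the Z-alkene makes H4a and H5 cis, the tether-endo transition state typical of such dienamides gives the cis ring fusion (H4a cis to H8a), and the C2 methyl group, held pseudoaxial by allylic 1,3-strain with the carbamate, sends the olefin to the diene face that places H8a cis to H2.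

Step 9
Reactants: 16 benzyl (2R,3S,4aR,5R,8aS)-3-(benzyloxy)-5-[(5R)-5-{[tert-butyl(dimethyl)silyl]oxy}octyl]-2-methyl-3,4,4a,5,6,8a-hexahydroquinoline-1(2H)-carboxylate
Product: 18 tert-butyl (2R,3S,4aR,5R,8aS)-5-[(5R)-5-{[tert-butyl(dimethyl)silyl]oxy}octyl]-3-hydroxy-2-methyloctahydroquinoline-1(2H)-carboxylate, via amino alcohol 17 (not isolated)
Conditions: H2 (4 atm), Pd(OH)2/C, EtOAc–EtOH, rt; filter; then Boc2O, Et3N, 50 °C
Reagents that add atoms: di-tert-butyl dicarbonate, CC(C)(C)OC(=O)OC(=O)OC(C)(C)C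
Why: Heterogeneous hydrogenation saturates C7=C8 and hydrogenolyses both the benzyl carbamate and the benzyl ether, and the liberated secondary amine 17 is recaptured as the acid-labile Boc carbamate (carbamate exchange) while no stereocentre is formed or disturbed.

Step 10
Reactants: 18 tert-butyl (2R,3S,4aR,5R,8aS)-5-[(5R)-5-{[tert-butyl(dimethyl)silyl]oxy}octyl]-3-hydroxy-2-methyloctahydroquinoline-1(2H)-carboxylate; 19 (2E)-oct-2-enoic acid
Product: 21 tert-butyl (2R,3S,4aR,5R,8aS)-5-[(5R)-5-{[tert-butyl(dimethyl)silyl]oxy}octyl]-2-methyl-3-{[(2E)-oct-2-enoyl]oxy}octahydroquinoline-1(2H)-carboxylate, via mixed anhydride 20 (not isolated)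
Conditions: 19, 2,4,6-trichlorobenzoyl chloride, Et3N, THF, rt; then 18, DMAP, toluene, rt → 40 °C
Reagents that add atoms: none
Why: Yamaguchi esterification through mixed anhydride 20 acylates the hindered C3 hydroxyl with retention at C3 while nitrogen is blocked as the Boc carbamate and the side-chain oxygen as the silyl ether.

Step 11
Reactants: 21 tert-butyl (2R,3S,4aR,5R,8aS)-5-[(5R)-5-{[tert-butyl(dimethyl)silyl]oxy}octyl]-2-methyl-3-{[(2E)-oct-2-enoyl]oxy}octahydroquinoline-1(2H)-carboxylate
Product: 22 (2R,3S,4aR,5R,8aS)-5-[(5R)-5-hydroxyoctyl]-2-methyldecahydroquinolin-3-yl (2E)-oct-2-enoate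
Conditions: TFA/CH2Cl2/H2O (9:9:1), 0 °C → rt; then aq NaHCO3
Reagents that add atoms: none
Why: Acidolysis removes the Boc carbamate and the silyl ether in one operation, and keeping the amine protonated until the mild basic work-up avoids O-to-N acyl transfer and conjugate addition to the enoate.

**Compound list**

1 | (2R)-2-propyloxirane | CCC[C@@H]1CO1 | starting material
2 | 5-bromopent-1-ene | C=CCCCBr | starting material
3 | pent-4-enylmagnesium bromide | C=CCCC[Mg]Br | intermediate
4 | (4R)-dec-9-en-4-ol | C=CCCCC[C@H](O)CCC | intermediate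
5 | tert-butyl{[(4R)-dec-9-en-4-yl]oxy}dimethylsilane | C=CCCCC[C@H](O[Si](C)(C)C(C)(C)C)CCC | intermediate
6 | tert-butyl N-[(2R)-1-hydroxypropan-2-yl]carbamate (N-Boc-D-alaninol) | C[C@H](CO)NC(=O)OC(C)(C)C | starting material
7 | prop-2-en-1-yl acetate (allyl acetate) | C=CCOC(C)=O | starting material
8 | tert-butyl N-[(2R)-1-oxopropan-2-yl]carbamate (N-Boc-D-alaninal) | C[C@H](C=O)NC(=O)OC(C)(C)C | intermediate
9 | tert-butyl N-[(2R,3S)-3-hydroxyhex-5-en-2-yl]carbamate | C[C@@H](NC(=O)OC(C)(C)C)[C@@H](O)CC=C | intermediate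
10 | tert-butyl N-[(2R,3S)-3-(benzyloxy)hex-5-en-2-yl]carbamate | C[C@@H](NC(=O)OC(C)(C)C)[C@@H](OCc1ccccc1)CC=C | intermediate
11 | tert-butyl N-[(2R,3S,5Z,11R)-3-(benzyloxy)-11-{[tert-butyl(dimethyl)silyl]oxy}tetradec-5-en-2-yl]carbamate | C[C@@H](NC(=O)OC(C)(C)C)[C@@H](OCc1ccccc1)C/C=C\CCCC[C@H](O[Si](C)(C)C(C)(C)C)CCC | intermediate
12 | (2R,3S,5Z,11R)-3-(benzyloxy)-11-{[tert-butyl(dimethyl)silyl]oxy}tetradec-5-en-2-amine | C[C@@H](N)[C@@H](OCc1ccccc1)C/C=C\CCCC[C@H](O[Si](C)(C)C(C)(C)C)CCC | intermediate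
13 | (2E)-but-2-enal (crotonaldehyde) | C/C=C/C=O | starting material
14 | (1E,2E)-N-[(2R,3S,5Z,11R)-3-(benzyloxy)-11-{[tert-butyl(dimethyl)silyl]oxy}tetradec-5-en-2-yl]but-2-en-1-imine | C[C@@H](/N=C/C=C/C)[C@@H](OCc1ccccc1)C/C=C\CCCC[C@H](O[Si](C)(C)C(C)(C)C)CCC | intermediate
15 | benzyl N-[(1E)-buta-1,3-dien-1-yl]-N-[(2R,3S,5Z,11R)-3-(benzyloxy)-11-{[tert-butyl(dimethyl)silyl]oxy}tetradec-5-en-2-yl]carbamate | C[C@@H](N(/C=C/C=C)C(=O)OCc1ccccc1)[C@@H](OCc1ccccc1)C/C=C\CCCC[C@H](O[Si](C)(C)C(C)(C)C)CCC | intermediate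
16 | benzyl (2R,3S,4aR,5R,8aS)-3-(benzyloxy)-5-[(5R)-5-{[tert-butyl(dimethyl)silyl]oxy}octyl]-2-methyl-3,4,4a,5,6,8a-hexahydroquinoline-1(2H)-carboxylate | C(c1ccccc1)O[C@H]1C[C@@H]2[C@H](CCCC[C@H](O[Si](C)(C)C(C)(C)C)CCC)CC=C[C@@H]2N(C(=O)OCc2ccccc2)[C@@H]1C | intermediate
17 | (2R,3S,4aR,5R,8aS)-5-[(5R)-5-{[tert-butyl(dimethyl)silyl]oxy}octyl]-2-methyldecahydroquinolin-3-ol | O[C@H]1C[C@@H]2[C@H](CCCC[C@H](O[Si](C)(C)C(C)(C)C)CCC)CCC[C@@H]2N[C@@H]1C | intermediate
18 | tert-butyl (2R,3S,4aR,5R,8aS)-5-[(5R)-5-{[tert-butyl(dimethyl)silyl]oxy}octyl]-3-hydroxy-2-methyloctahydroquinoline-1(2H)-carboxylate | O[C@H]1C[C@@H]2[C@H](CCCC[C@H](O[Si](C)(C)C(C)(C)C)CCC)CCC[C@@H]2N(C(=O)OC(C)(C)C)[C@@H]1C | intermediate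
19 | (2E)-oct-2-enoic acid | CCCCC/C=C/C(=O)O | starting material
20 | (2E)-oct-2-enoic 2,4,6-trichlorobenzoic anhydride | CCCCC/C=C/C(=O)OC(=O)c1c(Cl)cc(Cl)cc1Cl | intermediate
21 | tert-butyl (2R,3S,4aR,5R,8aS)-5-[(5R)-5-{[tert-butyl(dimethyl)silyl]oxy}octyl]-2-methyl-3-{[(2E)-oct-2-enoyl]oxy}octahydroquinoline-1(2H)-carboxylate | CCCCC/C=C/C(=O)O[C@H]1C[C@@H]2[C@H](CCCC[C@H](O[Si](C)(C)C(C)(C)C)CCC)CCC[C@@H]2N(C(=O)OC(C)(C)C)[C@@H]1C | intermediate
22 | (2R,3S,4aR,5R,8aS)-5-[(5R)-5-hydroxyoctyl]-2-methyldecahydroquinolin-3-yl (2E)-oct-2-enoate | CCCCC/C=C/C(=O)O[C@H]1C[C@@H]2[C@H](CCCC[C@H](O)CCC)CCC[C@@H]2N[C@@H]1C | target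

**Step count and risks**

Total step count: 11. Longest linear sequence: 9 steps (6 → 22, steps 3 to 11); the side-chain branch (steps 1 and 2) joins at step 5.

The three steps most likely to fail:

Step 8 (intramolecular Diels–Alder). The dienophile is an unactivated cis-1,2-dialkyl olefin, so the reaction needs about 200 °C, and the endo and facial preferences rest on analogy with simpler dienamides rather than on this substrate. The fallback leaves the thermal pericyclic manifold and is the weakest of the three, because it keeps the same disconnection and has no direct precedent for a dienyl carbamate with an internal cis-olefin. It sets out from 15 and comes back at 16. The two C–C bonds are made by a rhodium-templated stepwise [4+2] with a cationic monovalent rhodium catalyst generated from [Rh(cod)Cl]2 and AgSbF6 in 1,2-dichloroethane/2,2,2-trifluoroethanol at 40–60 °C. The diene and olefin bind to the metal, oxidative cyclisation gives a rhodacycle, and reductive elimination closes the cyclohexene. Both new bonds are delivered to the same face of the olefin, so the cis relationship of H4a and H5 is kept, and the low temperature removes the thermal side reactions. This fallback makes no compound outside the list (F0).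

Step 5 (Z-selective cross-metathesis). Two unbiased terminal olefins can give homodimers, and any E-isomer would carry through to the C5 epimer. The fallback replaces metathesis by a salt-free Wittig olefination; it sets out from 10 and 5 and comes back at 11. Ozonolysis of 10 (O3, CH2Cl2/MeOH, −78 °C; Me2S) gives the aldehyde tert-butyl N-[(2R,3S)-3-(benzyloxy)-5-oxopentan-2-yl]carbamate F1. Ozonolysis of 5 with NaBH4 work-up gives the alcohol (6R)-6-{[tert-butyl(dimethyl)silyl]oxy}nonan-1-ol F2. I2, PPh3 and imidazole convert it into the iodide tert-butyl{[(4R)-9-iodononan-4-yl]oxy}dimethylsilane F3, and PPh3 in refluxing MeCN gives the phosphonium salt {(6R)-6-{[tert-butyl(dimethyl)silyl]oxy}nonyl}triphenylphosphonium iodide F4. Deprotonation with NaN(SiMe3)2 (THF, −78 °C) gives the ylide {(6R)-6-{[tert-butyl(dimethyl)silyl]oxy}nonylidene}triphenylphosphorane F5, which with F1 gives the cis-olefin 11 through the kinetic oxaphosphetane.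

Step 3 (catalytic allylation of the amino alcohol). The sense and level of catalyst control on this β-stereogenic alcohol decide the C3 configuration, and a slow coupling would let aldehyde 8 epimerise. The fallback separates oxidation and C–C bond formation and uses a stoichiometric chiral allylborane; it sets out from 6 and comes back at 9. Dess–Martin oxidation of 6 (CH2Cl2, 0 °C) gives aldehyde 8, now isolated and used at once. Brown allylboration with (−)-B-allyldiisopinocampheylborane (from (+)-α-pinene; Et2O, −78 °C; NaOH/H2O2 work-up) attacks its Si face under reagent control to give 9. This fallback makes no compound outside the list (F0).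

**Further compounds**

F0 | step 3 | none | none
F1 | step 5 | tert-butyl N-[(2R,3S)-3-(benzyloxy)-5-oxopentan-2-yl]carbamate | C[C@@H](NC(=O)OC(C)(C)C)[C@@H](OCc1ccccc1)CC=O
F2 | step 5 | (6R)-6-{[tert-butyl(dimethyl)silyl]oxy}nonan-1-ol | OCCCCC[C@H](O[Si](C)(C)C(C)(C)C)CCC
F3 | step 5 | tert-butyl{[(4R)-9-iodononan-4-yl]oxy}dimethylsilane | ICCCCC[C@H](O[Si](C)(C)C(C)(C)C)CCC
F4 | step 5 | {(6R)-6-{[tert-butyl(dimethyl)silyl]oxy}nonyl}triphenylphosphonium iodide | [I-].c1ccccc1[P+](c1ccccc1)(c1ccccc1)CCCCC[C@H](O[Si](C)(C)C(C)(C)C)CCC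
F5 | step 5 | {(6R)-6-{[tert-butyl(dimethyl)silyl]oxy}nonylidene}triphenylphosphorane | c1ccccc1P(c1ccccc1)(c1ccccc1)=CCCCC[C@H](O[Si](C)(C)C(C)(C)C)CCC
F0 | step 8 | none | none
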